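The target is two 4-aryl-3,4-dihydrocoumarins joined C3–C3′: the 5,7-dioxygenated half (ring A, 3,4-trans) and the 5,6,7,8-tetraoxygenated half (ring B, 3′,4′-cis). It is reached by global O-demethylation of octamethyl ether 20, whose cis ring B lactone comes from syn-hydrogenation of a flat 4-arylcoumarin in 19.
Key disconnection: the δ-lactone of the ring A half is opened at O1–C8a and at C3–C4, which gives the bis-silyl ketene acetal 10 of a coumarin-3-acetic acid and the racemic ortho-bromobenzhydryl acetate 16.
Enabling feature: C4 of the ring A lactone is a doubly benzylic methine between ring A (oxygenated at C5 and C7) and the 4-oxygenated phenyl ring, so its planar cation forms easily and erases the configuration of 16. C8a is ortho to C4a, so the carboxylate on C2 reaches it in a six-membered closure, and C3 is α to the carbonyl and allylic, so it equilibrates to trans.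
Ring order: pyranone of the ring B half by Pechmann condensation (step 3), then the lactone of the ring A half (step 8), then saturation of the ring B pyranone (step 9); rings A and B are bought as arenes.

Key step: step 8

Assumption: the sense of induction of the chiral acid in step 8 cannot be predicted with confidence; the catalyst enantiomer that leads to the 4R centre is assigned by a test reaction.

Step 1
Reactants: 1 1,2,3,4-tetramethoxybenzene
Product: 4 2,3,4,5-tetramethoxyphenol, via aryllithium 2 (not isolated), via boronate 3 (not isolated)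
Conditions: n-BuLi, TMEDA, THF, 0 °C; B(OMe)3, −78 → 23 °C; 30% H2O2, AcOH, 0 → 23 °C
Reagents that add atoms: hydrogen peroxide (OO)
Why: Methoxy-directed ortho-lithiation at the only type of ring C–H, borylation and oxidative 1,2-aryl shift from boron to oxygen (lithiation–borylation–oxidation) should place the hydroxyl group next to the four contiguous methoxy groups.

Step 2
Reactants: 5 ethyl 3-(4-methoxyphenyl)-3-oxopropanoate; 6 ethyl bromoacetate
Product: 7 diethyl 2-(4-methoxybenzoyl)butanedioate (racemic)
Conditions: K2CO3, acetone, 56 °C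
Reagents that add atoms: none
Why: SN2 C-alkylation of the stabilised β-keto ester enolate should give the 2-aroylsuccinate, whose stereocentre is irrelevant because it becomes sp2 in step 3.

Step 3
Reactants: 4 2,3,4,5-tetramethoxyphenol; 7 diethyl 2-(4-methoxybenzoyl)butanedioate
Product: 8 ethyl 2-[5,6,7,8-tetramethoxy-4-(4-methoxyphenyl)-2-oxo-2H-chromen-3-yl]acetate
Conditions: MeSO3H, 23 → 45 °C
Reagents that add atoms: none
Why: Pechmann condensation (transesterification of the phenol, acid-mediated attack of the activated ketone on the single free ortho position, dehydration) should close the pyranone of the ring B half with the aryl group on C4′ and the acetate arm on C3′.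

Step 4
Reactants: 8 ethyl 2-[5,6,7,8-tetramethoxy-4-(4-methoxyphenyl)-2-oxo-2H-chromen-3-yl]acetate
Product: 9 2-[5,6,7,8-tetramethoxy-4-(4-methoxyphenyl)-2-oxo-2H-chromen-3-yl]acetic acid
Conditions: 6 M HCl, AcOH, 90 °C
Reagents that add atoms: water (O)
Why: Acid-catalysed ester hydrolysis should free the side-chain acid while the coumarin lactone, which is stable and recloses under acid, and the aryl methyl ethers stay intact.

Step 5
Reactants: 9 2-[5,6,7,8-tetramethoxy-4-(4-methoxyphenyl)-2-oxo-2H-chromen-3-yl]acetic acid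
Product: 10 3-[2,2-bis(trimethylsilyloxy)ethenyl]-5,6,7,8-tetramethoxy-4-(4-methoxyphenyl)-2H-chromen-2-one
Conditions: LiN(iPr)2 (2.3 equiv), Me3SiCl (2.6 equiv), THF, −78 → 0 °C; used crude under argon
Reagents that add atoms: chlorotrimethylsilane (C[Si](C)(C)Cl)
Why: In-situ double deprotonation–silylation of the acid (silyl ester first, then enolisation of the CH2 flanked by the ester and the coumarin C3′=C4′ bond) should give the bis-silyl ketene acetal, a carboxylic acid C,O-dinucleophile equivalent that has no E/Z isomers.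

Step 6
Reactants: 11 1-bromo-3,5-dimethoxybenzene
Product: 13 2-bromo-4,6-dimethoxybenzaldehyde, via iminium salt 12 (not isolated)
Conditions: POCl3, DMF, 0 → 90 °C; then H2O, 23 °C
Reagents that add atoms: N,N-dimethylformamide (CN(C)C=O); water (O)
Why: Vilsmeier–Haack formylation should occur para to one methoxy group and ortho to the other, next to bromine and not between the two methoxy groups, and hydrolysis of the iminium salt gives the aldehyde.

Step 7
Reactants: 13 2-bromo-4,6-dimethoxybenzaldehyde; 14 (4-methoxyphenyl)magnesium bromide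
Product: 16 (2-bromo-4,6-dimethoxyphenyl)(4-methoxyphenyl)methyl acetate (racemic), via magnesium alkoxide 15 (not isolated)
Conditions: THF, −78 → 0 °C; then Ac2O, 0 → 23 °C
Reagents that add atoms: acetic anhydride (CC(=O)OC(C)=O)
Why: Grignard addition to the aldehyde and acetylation of the magnesium alkoxide in the same flask should give the racemic benzhydryl acetate, whose configuration does not matter because step 8 passes through the planar cation.

Step 8
Reactants: 10 3-[2,2-bis(trimethylsilyloxy)ethenyl]-5,6,7,8-tetramethoxy-4-(4-methoxyphenyl)-2H-chromen-2-one; 16 (2-bromo-4,6-dimethoxyphenyl)(4-methoxyphenyl)methyl acetate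
Product: 19 (3R,4R)-5,7-dimethoxy-4-(4-methoxyphenyl)-3-[5,6,7,8-tetramethoxy-4-(4-methoxyphenyl)-2-oxo-2H-chromen-3-yl]-3,4-dihydro-2H-chromen-2-one, via silyl ester 17 (not isolated), via cesium carboxylate 18 (not isolated)
Conditions: IDPi acid (chiral imidodiphosphorimidate, 5 mol %; enantiomer chosen for 4R), toluene, −78 °C; then CsF, CuI (10 mol %), 1,10-phenanthroline (20 mol %), DMF, 110 °C
Reagents that add atoms: none
Why: Proposed new method: the chiral acid is silylated by 10 to a silylium–imidodiphosphorimidate ion pair that abstracts acetate from racemic 16, and the planar, doubly aryl-stabilised C4 carbenium ion, held as a contact ion pair with the chiral anion, is attacked by the α-carbon of the ketene acetal to form C3–C4 and silyl ester 17 (enantioconvergent SN1 alkylation; closest known types are silylium-based counter-anion-directed Mukaiyama-type additions of bis-silyl ketene acetals and Lewis-acid SN1 alkylations of silyl ketene acetals with benzhydryl esters). CsF then unmasks the carboxylate 18, and CuI/phenanthroline joins its oxygen to C8a in place of bromide (intramolecular Ullmann-type O-arylation of a carboxylate, known for 2-haloaryl acids), so that the six-membered lactone closes by C(sp2)–O reductive elimination from a seven-membered aryl-copper carboxylate, formally a 6-exo closure. C4 (R) is set by the chiral counter-anion, both enantiomers of 16 converging on one cation; C3 is formed as a mixture and, being α to the new aryl ester and allylic to the coumarin, equilibrates under the basic closure conditions to the trans (3R,4R) lactone, in which the 4-aryl group is pseudoaxial and away from the peri 5-methoxy group. The step needs α- and not γ-attack of the dienyl ketene acetal (the γ-carbon is tetrasubstituted), facial discrimination at C4 (apolar solvent, −78 °C, tight ion pair) and O-arylation in preference to protodecarboxylation (dry fluoride, six-membered reach of the carboxylate to the ortho bromide).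

Step 9
Reactants: 19 (3R,4R)-5,7-dimethoxy-4-(4-methoxyphenyl)-3-[5,6,7,8-tetramethoxy-4-(4-methoxyphenyl)-2-oxo-2H-chromen-3-yl]-3,4-dihydro-2H-chromen-2-one
Product: 20 (3R,4R)-5,7-dimethoxy-4-(4-methoxyphenyl)-3-[(3S,4R)-5,6,7,8-tetramethoxy-4-(4-methoxyphenyl)-2-oxo-3,4-dihydro-2H-chromen-3-yl]-3,4-dihydro-2H-chromen-2-one
Conditions: H2 (60 bar), Pd(OH)2/C, EtOAc–AcOH, 50 °C
Reagents that add atoms: none
Why: Heterogeneous syn-hydrogenation of the tetrasubstituted coumarin C3′=C4′ bond delivers both hydrogens to one face, which makes the ring B lactone 3′,4′-cis, and with the C3–H of the ring A lactone eclipsing the alkene (allylic 1,3-strain) the catalyst should approach from the face flanked by the lactone carbonyl C2 and not from the face shielded by C4 and its peri-methoxylated ring A, which gives the 3′S,4′R centres.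

Step 10
Reactants: 20 (3R,4R)-5,7-dimethoxy-4-(4-methoxyphenyl)-3-[(3S,4R)-5,6,7,8-tetramethoxy-4-(4-methoxyphenyl)-2-oxo-3,4-dihydro-2H-chromen-3-yl]-3,4-dihydro-2H-chromen-2-one
Product: 21 (3R,4R)-5,7-dihydroxy-4-(4-hydroxyphenyl)-3-[(3S,4R)-5,6,7,8-tetrahydroxy-4-(4-hydroxyphenyl)-2-oxo-3,4-dihydro-2H-chromen-3-yl]-3,4-dihydro-2H-chromen-2-one
Conditions: BBr3 (20 equiv), CH2Cl2, −78 → 0 °C; then degassed H2O, argon
Reagents that add atoms: none
Why: Lewis-acid cleavage of all eight aryl methyl ethers with BBr3 should release the target, since the two aryl lactones survive or reclose on acidic work-up and no base is present that could epimerise the cis lactone.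

Compound list
1 | 1,2,3,4-tetramethoxybenzene | COc1ccc(OC)c(OC)c1OC | starting material
2 | (2,3,4,5-tetramethoxyphenyl)lithium | [Li]c1cc(OC)c(OC)c(OC)c1OC | intermediate
3 | dimethyl (2,3,4,5-tetramethoxyphenyl)boronate | COB(OC)c1cc(OC)c(OC)c(OC)c1OC | intermediate
4 | 2,3,4,5-tetramethoxyphenol | COc1cc(O)c(OC)c(OC)c1OC | intermediate
5 | ethyl 3-(4-methoxyphenyl)-3-oxopropanoate | CCOC(=O)CC(=O)c1ccc(OC)cc1 | starting material
6 | ethyl bromoacetate | CCOC(=O)CBr | starting material
7 | diethyl 2-(4-methoxybenzoyl)butanedioate (racemic) | CCOC(=O)CC(C(=O)OCC)C(=O)c1ccc(OC)cc1 | intermediate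
8 | ethyl 2-[5,6,7,8-tetramethoxy-4-(4-methoxyphenyl)-2-oxo-2H-chromen-3-yl]acetate | CCOC(=O)CC1=C(c2ccc(OC)cc2)c2c(OC)c(OC)c(OC)c(OC)c2OC1=O | intermediate
9 | 2-[5,6,7,8-tetramethoxy-4-(4-methoxyphenyl)-2-oxo-2H-chromen-3-yl]acetic acid | OC(=O)CC1=C(c2ccc(OC)cc2)c2c(OC)c(OC)c(OC)c(OC)c2OC1=O | intermediate
10 | 3-[2,2-bis(trimethylsilyloxy)ethenyl]-5,6,7,8-tetramethoxy-4-(4-methoxyphenyl)-2H-chromen-2-one | C[Si](C)(C)OC(O[Si](C)(C)C)=CC1=C(c2ccc(OC)cc2)c2c(OC)c(OC)c(OC)c(OC)c2OC1=O | intermediate
11 | 1-bromo-3,5-dimethoxybenzene | COc1cc(Br)cc(OC)c1 | starting material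
12 | N-[(2-bromo-4,6-dimethoxyphenyl)methylidene]-N-methylmethanaminium chloride | C[N+](C)=Cc1c(Br)cc(OC)cc1OC.[Cl-] | intermediate
13 | 2-bromo-4,6-dimethoxybenzaldehyde | O=Cc1c(Br)cc(OC)cc1OC | intermediate
14 | (4-methoxyphenyl)magnesium bromide | COc1ccc([Mg]Br)cc1 | starting material
15 | bromomagnesium (2-bromo-4,6-dimethoxyphenyl)(4-methoxyphenyl)methanolate (racemic) | COc1ccc(cc1)C(O[Mg]Br)c1c(Br)cc(OC)cc1OC | intermediate
16 | (2-bromo-4,6-dimethoxyphenyl)(4-methoxyphenyl)methyl acetate (racemic) | CC(=O)OC(c1ccc(OC)cc1)c1c(Br)cc(OC)cc1OC | intermediate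
17 | trimethylsilyl (3R)-3-(2-bromo-4,6-dimethoxyphenyl)-3-(4-methoxyphenyl)-2-[5,6,7,8-tetramethoxy-4-(4-methoxyphenyl)-2-oxo-2H-chromen-3-yl]propanoate (both C2 epimers) | COc1cc(OC)c(c(Br)c1)[C@@H](c1ccc(OC)cc1)C(C(=O)O[Si](C)(C)C)C1=C(c2ccc(OC)cc2)c2c(OC)c(OC)c(OC)c(OC)c2OC1=O | intermediate
18 | cesium (3R)-3-(2-bromo-4,6-dimethoxyphenyl)-3-(4-methoxyphenyl)-2-[5,6,7,8-tetramethoxy-4-(4-methoxyphenyl)-2-oxo-2H-chromen-3-yl]propanoate (both C2 epimers) | COc1cc(OC)c(c(Br)c1)[C@@H](c1ccc(OC)cc1)C(C(=O)[O-])C1=C(c2ccc(OC)cc2)c2c(OC)c(OC)c(OC)c(OC)c2OC1=O.[Cs+] | intermediate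
19 | (3R,4R)-5,7-dimethoxy-4-(4-methoxyphenyl)-3-[5,6,7,8-tetramethoxy-4-(4-methoxyphenyl)-2-oxo-2H-chromen-3-yl]-3,4-dihydro-2H-chromen-2-one (3,4-trans) | O=C1Oc2cc(OC)cc(OC)c2[C@@H](c2ccc(OC)cc2)[C@@H]1C1=C(c2ccc(OC)cc2)c2c(OC)c(OC)c(OC)c(OC)c2OC1=O | intermediate
20 | (3R,4R)-5,7-dimethoxy-4-(4-methoxyphenyl)-3-[(3S,4R)-5,6,7,8-tetramethoxy-4-(4-methoxyphenyl)-2-oxo-3,4-dihydro-2H-chromen-3-yl]-3,4-dihydro-2H-chromen-2-one | O=C1Oc2cc(OC)cc(OC)c2[C@@H](c2ccc(OC)cc2)[C@@H]1[C@H]1C(=O)Oc2c(OC)c(OC)c(OC)c(OC)c2[C@H]1c1ccc(OC)cc1 | intermediate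
21 | (3R,4R)-5,7-dihydroxy-4-(4-hydroxyphenyl)-3-[(3S,4R)-5,6,7,8-tetrahydroxy-4-(4-hydroxyphenyl)-2-oxo-3,4-dihydro-2H-chromen-3-yl]-3,4-dihydro-2H-chromen-2-one | O=C1Oc2cc(O)cc(O)c2[C@@H](c2ccc(O)cc2)[C@@H]1[C@H]1C(=O)Oc2c(O)c(O)c(O)c(O)c2[C@H]1c1ccc(O)cc1 | target

Total step count: 10. Longest linear sequence: 7 steps (1, 3, 4, 5, 8, 9, 10).

Steps most likely to fail

Step 8. The chiral anion may discriminate the two faces of the loosely paired diarylcarbenium ion poorly, the acid may protodesilylate the ketene acetal, and the C–O coupling at the hindered bromide may be outrun by protodecarboxylation. The fallback uses known chemistry and replaces asymmetric catalysis by resolution. It sets out from 10 and 16: an achiral Mukaiyama-type SN1 alkylation (Me3SiOTf, CH2Cl2, −78 °C, aqueous work-up) should give racemic 3-(2-bromo-4,6-dimethoxyphenyl)-3-(4-methoxyphenyl)-2-[5,6,7,8-tetramethoxy-4-(4-methoxyphenyl)-2-oxo-2H-chromen-3-yl]propanoic acid F1 as a mixture of stereoisomers, which is isolated. Ullmann-type lactonisation with epimerisation at C3 (CuI, 1,10-phenanthroline, Cs2CO3, DMF, 110 °C) should then give the racemic trans lactone, and preparative chromatography on a chiral stationary phase separates 19 from its (3S,4S) enantiomer F2. The route is rejoined at 19.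

Step 9. The tetrasubstituted, hindered alkene may not be reduced, the facial selectivity may be poor, and palladium hydride may shift the double bond toward C3 of the ring A lactone and scramble that centre. The fallback makes the reduction carboxylate-directed and catalyst-controlled. It sets out from 19: LiOH in aqueous THF opens both lactones to the tetralithium salt of the ring-opened (Z)-bis(hydroxy acid) F3. Its tetrasubstituted acrylate is hydrogenated with Ru(OAc)2(BINAP), H2 and MeOH (ligand enantiomer chosen for the 3′S,4′R sense; syn addition keeps the cis relationship) to the saturated tetralithium salt F4. Acidification with HCl recloses both lactones and rejoins the route at 20.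

Step 3. Ring closure at the crowded ortho position with an α-branched aroylacetate may be slow, and sulfonation or partial demethylation may compete. The fallback builds the pyranone by acylation and intramolecular condensation instead. It sets out from 4: TiCl4-mediated Friedel–Crafts ortho-acylation with 4-methoxybenzoyl chloride should give (2-hydroxy-3,4,5,6-tetramethoxyphenyl)(4-methoxyphenyl)methanone F5. O-Acylation with ethyl 4-chloro-4-oxobutanoate (Et3N, CH2Cl2) gives 2-(4-methoxybenzoyl)-3,4,5,6-tetramethoxyphenyl ethyl butanedioate F6. Base-mediated intramolecular Knoevenagel-type condensation of the aryl ester CH2 with the diaryl ketone (DBU, toluene, 110 °C) and dehydration rejoin the route at 8.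

Further compounds
F1 | step 8 | 3-(2-bromo-4,6-dimethoxyphenyl)-3-(4-methoxyphenyl)-2-[5,6,7,8-tetramethoxy-4-(4-methoxyphenyl)-2-oxo-2H-chromen-3-yl]propanoic acid (all stereoisomers) | COc1cc(OC)c(c(Br)c1)C(c1ccc(OC)cc1)C(C(=O)O)C1=C(c2ccc(OC)cc2)c2c(OC)c(OC)c(OC)c(OC)c2OC1=O
F2 | step 8 | (3S,4S)-5,7-dimethoxy-4-(4-methoxyphenyl)-3-[5,6,7,8-tetramethoxy-4-(4-methoxyphenyl)-2-oxo-2H-chromen-3-yl]-3,4-dihydro-2H-chromen-2-one (enantiomer of 19) | O=C1Oc2cc(OC)cc(OC)c2[C@H](c2ccc(OC)cc2)[C@H]1C1=C(c2ccc(OC)cc2)c2c(OC)c(OC)c(OC)c(OC)c2OC1=O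
F3 | step 9 | tetralithium salt of the ring-opened (Z)-bis(hydroxy acid) of 19 (both lactones opened, acrylate carboxylate cis to ring B, ring A half centres unchanged) | [O-]c1cc(OC)cc(OC)c1[C@@H](c1ccc(OC)cc1)[C@@H](C(=O)[O-])/C(C(=O)[O-])=C(\c1ccc(OC)cc1)c1c(OC)c(OC)c(OC)c(OC)c1[O-].[Li+].[Li+].[Li+].[Li+]
F4 | step 9 | tetralithium salt of the ring-opened bis(hydroxy acid) of 20 | [O-]c1cc(OC)cc(OC)c1[C@@H](c1ccc(OC)cc1)[C@@H](C(=O)[O-])[C@@H](C(=O)[O-])[C@H](c1ccc(OC)cc1)c1c(OC)c(OC)c(OC)c(OC)c1[O-].[Li+].[Li+].[Li+].[Li+]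
F5 | step 3 | (2-hydroxy-3,4,5,6-tetramethoxyphenyl)(4-methoxyphenyl)methanone | COc1ccc(cc1)C(=O)c1c(O)c(OC)c(OC)c(OC)c1OC
F6 | step 3 | 2-(4-methoxybenzoyl)-3,4,5,6-tetramethoxyphenyl ethyl butanedioate | CCOC(=O)CCC(=O)Oc1c(OC)c(OC)c(OC)c(OC)c1C(=O)c1ccc(OC)cc1
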